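(The numbers of this flask are made up; the rest is arithmetic.)

Late in a run of this scheme, the target standing in a flask is what the partner's supply has made, times the fraction of that target which substrate has not yet eaten. The make follows from the fraction of substrate left, the second factor is itself a fraction left, and both can be reckoned by hand.

    substrate + partner → target, rate k1*[substrate]^2*[partner] (k1 = 8.71 × 10⁻⁵ L² mol⁻² s⁻¹, Ea1 = 82.0 kJ mol⁻¹)
    substrate + target → side product (k2 = 3.78 × 10⁻⁵ L mol⁻¹ s⁻¹, Ea2 = 79.0 kJ mol⁻¹)
    partner → decomposed reagent (k3 = 4.23 × 10⁻⁵ s⁻¹, Ea3 = 106 kJ mol⁻¹)
    partner + protic impurity → quenched reagent (k4 = 3.57 × 10⁻⁴ L mol⁻¹ s⁻¹, Ea4 = 88.0 kJ mol⁻¹)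
    (constants at 50 °C)

| setting | Wednesday's | Tuesday's | Monday's |
|---|---|---|---|
| substrate | 0.29 M | 0.29 M | 0.29 M |
| partner | 5.00 equiv | 5.00 equiv | 5.00 equiv |
| protic impurity | 0.0870 M | 0.0870 M | 0.0870 M |
| temperature | 50 °C | 10 °C | 30 °C |
| time | 40 h | 40 h | 40 h |

- percentages count the substrate that a species holds: one side product counts as two
- all constants are for 50 °C and move with temperature by the activation energies

- the flask with the highest amount of target, in percent of the substrate charged ("all alike" if they lie within 1.5 percentage points) (Wednesday's / Tuesday's / Monday's / all alike)
- final target, as a percentage of the substrate charged, in Wednesday's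
- final target, as a percentage of the substrate charged, in Tuesday's
- final target, as a percentage of the substrate charged, in Monday's

Turned round, the question becomes: what would Wednesday's flask have to keep of its target to beat Monday's?

The target-forming rate is second order in substrate, so 1/c(substrate) climbs at a rate equal to the rate constant times c(partner). The fraction of substrate left is therefore 1/(1 + D). For the area under the partner's curve, take the partner charge less the protic impurity, decaying by the decomposition constant, with the constants moved to each temperature. Wednesday's then gets D = 0.812, Monday's 0.533 and Tuesday's 0.0657. This D, the rate constant times starting c(substrate) times that area, is the partner dose.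

The doses promise 44.8%, 34.8% and 6.17% of target, so Wednesday's is reckoned to make more than the others.

Wednesday's partner lives 6.57 h, shorter than the run. For the remaining hours its target fades in a pseudo-first-order way beside the substrate left, and 48.3% survives. Monday's target, counted as sitting on average half the time, keeps 92.9%, a rough count on the generous side. That gives Monday's 32.3% and Wednesday's 21.6%. To win, Wednesday's would have to keep 72.1%, more than its reckoned share. Tuesday's whole make is less than Monday's reckoned figure.

The forecast names Monday's, with 20% for Wednesday's, 6.3% for Tuesday's and 29.5% for Monday's, and sees Wednesday's “substrate and target consuming each other”. The reckoning here stands above it for Monday's and Wednesday's, with the same order.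

The run gives Monday's first at 29.9%, then Wednesday's at 19.9% and Tuesday's at 6.31%.

Part of Tuesday's shortfall is due to the time given: left 400 h, Tuesday's holds 31.8% target, not 6.31%. Its dose over those hours is reckoned at 0.594, which promises 37.3% of target before the side step takes its share. For the repeat of Monday's at 55 °C, the dose is 0.710, less than Wednesday's 0.812, and with the late fading reckoned as for Wednesday's it promises 11.2% target. That flask gives 12.5%.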